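**Retrosynthetic overview**

- The target is epigallocatechin-(4β→8)-epigallocatechin 3-O-gallate-(4β→8)-epigallocatechin. The plan rests on the three C5'–O bonds of the pyrogallol rings B, because the oxygen at C5' is all that separates each ring B from a catechol ring. These three bonds are made last, by C–H borylation–oxidation of an epicatechin-type trimer whose rings B are 2,2-dimethyl-1,3-benzodioxoles.
- Before that, the trimer is cut at its two C4–C8 interflavan bonds. The middle–bottom bond is formed first and the top–middle bond second, each by Lewis-acid arylation of a flavan C4 cation whose leaving group comes from DDQ oxidation.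
- All three flavan units (rings A, C and B, with C2 and C3 as 2R,3R) come from (−)-epicatechin, and the galloyl ring comes from gallic acid. No ring of the target is built; only the three dioxole ketal rings are closed (step 1) and opened again (step 11).

Key step: step 10

**Remarks on the chemistry**

- Flavan numbering is used (rings A, C, B; primed locants on ring B). TBS is tert-butyldimethylsilyl, Bpin is 4,4,5,5-tetramethyl-1,3,2-dioxaborolan-2-yl, and dtbpy is 4,4'-di-tert-butyl-2,2'-bipyridine.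
- The galloylated middle unit is built from (−)-epicatechin and pre-silylated gallic acid. Ketalisation of natural epicatechin gallate would also tie up the vicinal diol of its galloyl ring.
- The nucleophile is used in excess in steps 8 and 9 and the surplus is recovered by chromatography.

**Route**

Step 1
Reactants: 1 (−)-epicatechin
Product: 2 3',4'-O-isopropylidene-(−)-epicatechin
Conditions: Me2C(OMe)2, TsOH·H2O (cat.), acetone, rt, argon
Reagents that add atoms: 2,2-dimethoxypropane, COC(C)(C)OC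
Why: Acid-catalysed transketalisation can close a five-membered cyclic ketal only on the ortho-dihydroxy ring B, since the meta-related ring A phenols and the isolated 3-OH cannot form such a ring, and C2 and C3 are not touched.

Step 2
Reactants: 2 3',4'-O-isopropylidene-(−)-epicatechin
Product: 3 5,7-bis-O-TBS-3',4'-O-isopropylidene-(−)-epicatechin (3-OH free)
Conditions: TBSCl (2.2 equiv), imidazole, DMF, 0 °C → rt
Reagents that add atoms: tert-butyldimethylsilyl chloride, CC(C)(C)[Si](C)(C)Cl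
Why: Chemoselective O-silylation is much faster at the two acidic ring A phenols than at the hindered axial secondary 3-OH, so controlled stoichiometry should give the 5,7-bis(silyl ether).

Step 3
Reactants: 2 3',4'-O-isopropylidene-(−)-epicatechin
Product: 4 3,5,7-tris-O-TBS-3',4'-O-isopropylidene-(−)-epicatechin
Conditions: TBSOTf (3.6 equiv), 2,6-lutidine, CH2Cl2, 0 °C → rt
Reagents that add atoms: tert-butyldimethylsilyl triflate, CC(C)(C)[Si](C)(C)OS(=O)(=O)C(F)(F)F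
Why: The more electrophilic silyl triflate with 2,6-lutidine should silylate the hindered axial 3-OH as well as both phenols (exhaustive O-silylation) without touching the ketal or the stereocentres.

Step 4
Reactants: 4 3,5,7-tris-O-TBS-3',4'-O-isopropylidene-(−)-epicatechin
Product: 5 4β-(2-ethoxyethoxy)-3,5,7-tris-O-TBS-3',4'-O-isopropylidene-(−)-epicatechin (2,3-cis-3,4-trans)
Conditions: DDQ (2 equiv), 2-ethoxyethanol (5 equiv), CH2Cl2, rt
Reagents that add atoms: 2-ethoxyethanol, CCOCCO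
Why: DDQ benzylic oxidation removes hydride from C4 to give a cation stabilised by O1 and the 5- and 7-silyloxy groups of ring A, and the alcohol traps it on the β face, anti to the 3-OTBS and 2-aryl groups, which sets the temporary C4 centre as 3,4-trans.

Step 5
Reactants: 3 5,7-bis-O-TBS-3',4'-O-isopropylidene-(−)-epicatechin
Product: 6 4β-(2-ethoxyethoxy)-5,7-bis-O-TBS-3',4'-O-isopropylidene-(−)-epicatechin (3-OH free)
Conditions: DDQ (2 equiv), 2-ethoxyethanol (5 equiv), CH2Cl2, rt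
Reagents that add atoms: 2-ethoxyethanol, CCOCCO
Why: The same DDQ-mediated C4 oxidation tolerates the free 3-OH, which is not benzylic, and the alcohol again adds trans to the C3 oxygen under substrate control.

Step 6
Reactants: 7 gallic acid
Product: 9 3,4,5-tris(tert-butyldimethylsilyloxy)benzoic acid, via silyl ester 8 (not isolated)
Conditions: TBSCl (4.5 equiv), imidazole, DMF, rt; then AcOH/THF/H2O (3:1:1), rt
Reagents that add atoms: tert-butyldimethylsilyl chloride, CC(C)(C)[Si](C)(C)Cl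
Why: Exhaustive silylation of all four acidic OH groups is followed by selective hydrolysis of the far more labile silyl ester with aqueous acetic acid, which leaves the three aryl silyl ethers in place.

Step 7
Reactants: 6 4β-(2-ethoxyethoxy)-5,7-bis-O-TBS-3',4'-O-isopropylidene-(−)-epicatechin; 9 3,4,5-tris(tert-butyldimethylsilyloxy)benzoic acid
Product: 10 4β-(2-ethoxyethoxy)-5,7-bis-O-TBS-3',4'-O-isopropylidene-(−)-epicatechin 3-O-[3,4,5-tris(TBS-oxy)benzoate]
Conditions: DCC, DMAP, CH2Cl2, rt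
Reagents that add atoms: none
Why: Steglich esterification acylates the axial 3-OH under neutral conditions that spare the acid-labile benzylic 4-ether and all silyl ethers, with retention at C3 because the C3–O bond is not broken.

Step 8
Reactants: 10 galloylated 4β-(2-ethoxyethoxy) electrophile; 4 3,5,7-tris-O-TBS-3',4'-O-isopropylidene-(−)-epicatechin (4 equiv)
Product: 11 protected epicatechin 3-O-gallate-(4β→8)-epicatechin dimer (eight TBS ethers and two acetonides)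
Conditions: TMSOTf (0.5 equiv), CH2Cl2, −78 °C; Et3N quench
Reagents that add atoms: none
Why: Lewis-acid ionisation of the 4-alkoxy group gives the ring A-stabilised C4 cation, which undergoes Friedel–Crafts arylation by C8 of the excess nucleophile (C6 lies between two silyloxy groups), and attack anti to the 2-aryl and 3-acyloxy groups, reinforced by participation of the galloyl carbonyl on the α face, sets the new C4 stereocentre as 4β (3,4-trans).

Step 9
Reactants: 5 4β-(2-ethoxyethoxy)-3,5,7-tris-O-TBS-3',4'-O-isopropylidene-(−)-epicatechin (added slowly); 11 protected dimer (2 equiv)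
Product: 12 protected epicatechin-(4β→8)-epicatechin 3-O-gallate-(4β→8)-epicatechin trimer (eleven TBS ethers and three acetonides)
Conditions: TMSOTf (0.5 equiv), CH2Cl2, −78 °C; Et3N quench
Reagents that add atoms: none
Why: The same Friedel–Crafts flavan-4-yl arylation should take place at C8 of the upper, galloylated unit of 11, the only ring A position with a single flanking silyloxy group, and the arene enters anti to the α-oriented 2-aryl and 3-OTBS groups of the cation so that the second interflavan stereocentre is again 4β, while slow addition of 5 to excess 11 limits self-condensation.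

Step 10
Reactants: 12 protected trimer; 13 bis(pinacolato)diboron (6 equiv)
Product: 15 protected trimer bearing a free 5'-hydroxyl on each ring B, via tris(pinacolboronate) 14 (not isolated)
Conditions: [Ir(OMe)(cod)]2 (10 mol%), dtbpy (20 mol%), THF, 80 °C (sealed tube); then NaBO3·4H2O, THF/H2O, 0 °C → rt
Reagents that add atoms: sodium perborate (used as NaBO3·4H2O), [Na+].[O-]OB=O
Why: The dtbpy-ligated trivalent iridium tris(boryl) complex formed from [Ir(OMe)(cod)]2 and B2pin2 cleaves an aryl C–H bond through a pentavalent iridium aryl hydride (or the equivalent σ-bond-metathesis transition state), C–B reductive elimination releases the aryl boronate, and perborate then adds to boron and triggers 1,2-aryl migration to oxygen, so each C–B bond becomes a C–O bond at the same carbon. The closest known reaction type is the sterically governed iridium-catalysed C–H borylation of 1,3-benzodioxoles ortho to the ring oxygen, with oxidation of the boronate to the phenol in the same flask. No ring is closed and no stereocentre is formed, and the eight existing stereocentres are untouched because this catalyst does not activate sp3 C–H bonds and the oxidation is run cold in mildly basic aqueous THF. The selectivity needed is site selectivity among the aryl C–H bonds: on each ring B, C5'–H has only the small, tied-back dioxole oxygen as ortho neighbour, whereas C2'–H lies between C1' and O3' and C6'–H is ortho to the branched flavan C2; every C–H of the rings A (C6–H between two silyloxy groups, C8–H of the top unit between OTBS and O1) and of the galloyl ring (between the ester and OTBS) is flanked on both sides and should stay inert, and no benzyl or other unhindered arene is present to compete. Excess B2pin2 and a high catalyst loading are used so that all three remote rings B react, and the first boryl group on a ring blocks C6' against a second borylation.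

Step 11
Reactants: 15 protected trimer with three free 5'-hydroxyls
Product: 17 epigallocatechin-(4β→8)-epigallocatechin 3-O-gallate-(4β→8)-epigallocatechin (CNP0278699.1), via acetonide-free undecasilyl ether 16 (not isolated)
Conditions: TFA/H2O (9:1), CH2Cl2, 0 °C → rt, argon; evaporate; then HF·pyridine, pyridine/THF, 0 °C → rt; Me3SiOMe quench
Reagents that add atoms: none
Why: Aqueous trifluoroacetic acid hydrolyses the three aryl ketals while the silylated, less electron-rich rings A and the electron-withdrawing 3-O-galloyl group retard ipso-protonation and heterolysis of the interflavan bonds, and buffered HF·pyridine then cleaves every Si–O bond (Si–F bond formation) without base, so the ester, the stereocentres and the air-sensitive pyrogallol rings should survive, and any silyl ether already lost in the acid stage is of no consequence.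

**Compound list**

1 | (−)-epicatechin | O[C@@H]1Cc2c(O)cc(O)cc2O[C@@H]1c1ccc(O)c(O)c1 | starting material
2 | 3',4'-O-isopropylidene-(−)-epicatechin | O[C@@H]1Cc2c(O)cc(O)cc2O[C@@H]1c1ccc2OC(C)(C)Oc2c1 | intermediate
3 | 5,7-bis-O-TBS-3',4'-O-isopropylidene-(−)-epicatechin | O[C@@H]1Cc2c(O[Si](C)(C)C(C)(C)C)cc(O[Si](C)(C)C(C)(C)C)cc2O[C@@H]1c1ccc2OC(C)(C)Oc2c1 | intermediate
4 | 3,5,7-tris-O-TBS-3',4'-O-isopropylidene-(−)-epicatechin | CC(C)(C)[Si](C)(C)O[C@@H]1Cc2c(O[Si](C)(C)C(C)(C)C)cc(O[Si](C)(C)C(C)(C)C)cc2O[C@@H]1c1ccc2OC(C)(C)Oc2c1 | intermediate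
5 | 4β-(2-ethoxyethoxy)-3,5,7-tris-O-TBS-3',4'-O-isopropylidene-(−)-epicatechin | CCOCCO[C@H]1c2c(O[Si](C)(C)C(C)(C)C)cc(O[Si](C)(C)C(C)(C)C)cc2O[C@H](c2ccc3OC(C)(C)Oc3c2)[C@@H]1O[Si](C)(C)C(C)(C)C | intermediate
6 | 4β-(2-ethoxyethoxy)-5,7-bis-O-TBS-3',4'-O-isopropylidene-(−)-epicatechin | CCOCCO[C@H]1c2c(O[Si](C)(C)C(C)(C)C)cc(O[Si](C)(C)C(C)(C)C)cc2O[C@H](c2ccc3OC(C)(C)Oc3c2)[C@@H]1O | intermediate
7 | gallic acid | O=C(O)c1cc(O)c(O)c(O)c1 | starting material
8 | tert-butyldimethylsilyl 3,4,5-tris(tert-butyldimethylsilyloxy)benzoate | O=C(O[Si](C)(C)C(C)(C)C)c1cc(O[Si](C)(C)C(C)(C)C)c(O[Si](C)(C)C(C)(C)C)c(O[Si](C)(C)C(C)(C)C)c1 | intermediate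
9 | 3,4,5-tris(tert-butyldimethylsilyloxy)benzoic acid | O=C(O)c1cc(O[Si](C)(C)C(C)(C)C)c(O[Si](C)(C)C(C)(C)C)c(O[Si](C)(C)C(C)(C)C)c1 | intermediate
10 | 4β-(2-ethoxyethoxy)-5,7-bis-O-TBS-3',4'-O-isopropylidene-(−)-epicatechin 3-O-[3,4,5-tris(TBS-oxy)benzoate] | CCOCCO[C@H]1c2c(O[Si](C)(C)C(C)(C)C)cc(O[Si](C)(C)C(C)(C)C)cc2O[C@H](c2ccc3OC(C)(C)Oc3c2)[C@@H]1OC(=O)c1cc(O[Si](C)(C)C(C)(C)C)c(O[Si](C)(C)C(C)(C)C)c(O[Si](C)(C)C(C)(C)C)c1 | intermediate
11 | protected epicatechin 3-O-gallate-(4β→8)-epicatechin dimer | O=C(O[C@@H]1[C@@H](c2c(O[Si](C)(C)C(C)(C)C)cc(O[Si](C)(C)C(C)(C)C)c3c2O[C@H](c2ccc4OC(C)(C)Oc4c2)[C@H](O[Si](C)(C)C(C)(C)C)C3)c2c(O[Si](C)(C)C(C)(C)C)cc(O[Si](C)(C)C(C)(C)C)cc2O[C@@H]1c1ccc2OC(C)(C)Oc2c1)c1cc(O[Si](C)(C)C(C)(C)C)c(O[Si](C)(C)C(C)(C)C)c(O[Si](C)(C)C(C)(C)C)c1 | intermediate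
12 | protected epicatechin-(4β→8)-epicatechin 3-O-gallate-(4β→8)-epicatechin trimer | O=C(O[C@@H]1[C@@H](c2c(O[Si](C)(C)C(C)(C)C)cc(O[Si](C)(C)C(C)(C)C)c3c2O[C@H](c2ccc4OC(C)(C)Oc4c2)[C@H](O[Si](C)(C)C(C)(C)C)C3)c2c(O[Si](C)(C)C(C)(C)C)cc(O[Si](C)(C)C(C)(C)C)c([C@H]3c4c(O[Si](C)(C)C(C)(C)C)cc(O[Si](C)(C)C(C)(C)C)cc4O[C@H](c4ccc5OC(C)(C)Oc5c4)[C@@H]3O[Si](C)(C)C(C)(C)C)c2O[C@@H]1c1ccc2OC(C)(C)Oc2c1)c1cc(O[Si](C)(C)C(C)(C)C)c(O[Si](C)(C)C(C)(C)C)c(O[Si](C)(C)C(C)(C)C)c1 | intermediate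
13 | bis(pinacolato)diboron | CC1(C)OB(OC1(C)C)B1OC(C)(C)C(C)(C)O1 | starting material
14 | protected trimer with a Bpin group at C5' of each ring B | O=C(O[C@@H]1[C@@H](c2c(O[Si](C)(C)C(C)(C)C)cc(O[Si](C)(C)C(C)(C)C)c3c2O[C@H](c2cc(B5OC(C)(C)C(C)(C)O5)c4OC(C)(C)Oc4c2)[C@H](O[Si](C)(C)C(C)(C)C)C3)c2c(O[Si](C)(C)C(C)(C)C)cc(O[Si](C)(C)C(C)(C)C)c([C@H]3c4c(O[Si](C)(C)C(C)(C)C)cc(O[Si](C)(C)C(C)(C)C)cc4O[C@H](c4cc(B6OC(C)(C)C(C)(C)O6)c5OC(C)(C)Oc5c4)[C@@H]3O[Si](C)(C)C(C)(C)C)c2O[C@@H]1c1cc(B3OC(C)(C)C(C)(C)O3)c2OC(C)(C)Oc2c1)c1cc(O[Si](C)(C)C(C)(C)C)c(O[Si](C)(C)C(C)(C)C)c(O[Si](C)(C)C(C)(C)C)c1 | intermediate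
15 | protected trimer with a free 5'-hydroxyl on each ring B | O=C(O[C@@H]1[C@@H](c2c(O[Si](C)(C)C(C)(C)C)cc(O[Si](C)(C)C(C)(C)C)c3c2O[C@H](c2cc(O)c4OC(C)(C)Oc4c2)[C@H](O[Si](C)(C)C(C)(C)C)C3)c2c(O[Si](C)(C)C(C)(C)C)cc(O[Si](C)(C)C(C)(C)C)c([C@H]3c4c(O[Si](C)(C)C(C)(C)C)cc(O[Si](C)(C)C(C)(C)C)cc4O[C@H](c4cc(O)c5OC(C)(C)Oc5c4)[C@@H]3O[Si](C)(C)C(C)(C)C)c2O[C@@H]1c1cc(O)c2OC(C)(C)Oc2c1)c1cc(O[Si](C)(C)C(C)(C)C)c(O[Si](C)(C)C(C)(C)C)c(O[Si](C)(C)C(C)(C)C)c1 | intermediate
16 | undeca-O-TBS epigallocatechin-(4β→8)-epigallocatechin 3-O-gallate-(4β→8)-epigallocatechin with free pyrogallol rings B | O=C(O[C@@H]1[C@@H](c2c(O[Si](C)(C)C(C)(C)C)cc(O[Si](C)(C)C(C)(C)C)c3c2O[C@H](c2cc(O)c(O)c(O)c2)[C@H](O[Si](C)(C)C(C)(C)C)C3)c2c(O[Si](C)(C)C(C)(C)C)cc(O[Si](C)(C)C(C)(C)C)c([C@H]3c4c(O[Si](C)(C)C(C)(C)C)cc(O[Si](C)(C)C(C)(C)C)cc4O[C@H](c4cc(O)c(O)c(O)c4)[C@@H]3O[Si](C)(C)C(C)(C)C)c2O[C@@H]1c1cc(O)c(O)c(O)c1)c1cc(O[Si](C)(C)C(C)(C)C)c(O[Si](C)(C)C(C)(C)C)c(O[Si](C)(C)C(C)(C)C)c1 | intermediate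
17 | epigallocatechin-(4β→8)-epigallocatechin 3-O-gallate-(4β→8)-epigallocatechin (CNP0278699.1) | O=C(O[C@@H]1[C@@H](c2c(O)cc(O)c3c2O[C@H](c2cc(O)c(O)c(O)c2)[C@H](O)C3)c2c(O)cc(O)c([C@H]3c4c(O)cc(O)cc4O[C@H](c4cc(O)c(O)c(O)c4)[C@@H]3O)c2O[C@@H]1c1cc(O)c(O)c(O)c1)c1cc(O)c(O)c(O)c1 | target

**Step count and risk**

Total step count: 11. Longest linear sequence: 8 steps (steps 1, 2, 5, 7, 8, 9, 10 and 11).

Steps most likely to fail:

Step 10. The borylation may stop short at one or more of the three remote rings B of the crowded trimer, or aryl silyl ethers may be lost during the perborate oxidation, so that partially hydroxylated trimers form that cannot be separated. The fallback moves the same C–H oxidation to the monomer, where a single unhindered ring B reacts. It sets out from 3 (with 9 as in the main route) and returns to the route at 17. Compound 3 would be borylated under the conditions of step 10, its free 3-OH being carried as the pinacol borate in the bis-boron intermediate F1. Perborate in the same flask should then give 5,7-bis-O-TBS-3',4'-O-isopropylidene-(−)-epigallocatechin F2. TBSCl (1.1 equiv) and imidazole would silylate the new phenol selectively to the 5,7,5'-tris(silyl ether) F3. DDQ and 2-ethoxyethanol would convert part of F3 into the 4β-(2-ethoxyethoxy) alcohol F4, and Steglich esterification of F4 with 9 would give the galloylated electrophile F5. TMSOTf-mediated coupling of F5 with excess F3 should give the 4β→8 dimer F6, and coupling of F4 with F6 the fully oxygenated protected trimer F7. Aqueous TFA would remove the ketals to give the silyl ether F8, which HF·pyridine would convert without isolation into 17.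

Step 9. Self-condensation of the electrophile through its own unhindered C8 may outrun attack by the more hindered C8 of the dimer and lead to oligomers. The fallback blocks that position with bromine. It sets out from 4 and returns at 12. NBS in CH2Cl2 at −78 °C should brominate 4 at C8, the only ring A position not flanked by two silyloxy groups, to give the 8-bromo flavan F9. DDQ and 2-ethoxyethanol would convert it into the 8-bromo 4β-(2-ethoxyethoxy) electrophile F10, which can no longer act as a nucleophile and could be coupled with 11 in near-equimolar amounts (TMSOTf, CH2Cl2, −78 °C) to give the 8-bromo trimer F11. Hydrogenolysis of the aryl bromide (H2, Pd/C, Et3N, EtOAc) would then give 12.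

Step 11. Acid may cleave the C4–C8 interflavan bonds, or open ring C with epimerisation at C2, while the ketals are hydrolysed. The fallback exchanges the silyl ethers for electron-withdrawing benzyl carbonates before the acid step, so that the rings A cannot be protonated, and finishes by neutral hydrogenolysis. It sets out from 15 and returns at 17. HF·pyridine would first remove all silyl groups to give the tris-acetonide polyphenol F12. CbzCl and iPr2NEt in THF at 0 °C would convert its twelve phenols into the dodeca(benzyl carbonate) F13; any carbonate formed at a 3-hydroxyl would be lost in the final step. Aqueous TFA would hydrolyse the three ketals of this deactivated compound to give the hexaol F14, and H2 with Pd/C in EtOAc/MeOH would cleave all benzyl carbonates to give 17.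

**Further compounds**

F1 | step 10 | 3-O-Bpin-5'-Bpin derivative of 3 (in-flask intermediate) | CC1(C)OB(O[C@@H]2Cc3c(O[Si](C)(C)C(C)(C)C)cc(O[Si](C)(C)C(C)(C)C)cc3O[C@@H]2c2cc(B3OC(C)(C)C(C)(C)O3)c3OC(C)(C)Oc3c2)OC1(C)C
F2 | step 10 | 5,7-bis-O-TBS-3',4'-O-isopropylidene-(−)-epigallocatechin | O[C@@H]1Cc2c(O[Si](C)(C)C(C)(C)C)cc(O[Si](C)(C)C(C)(C)C)cc2O[C@@H]1c1cc(O)c2OC(C)(C)Oc2c1
F3 | step 10 | 5,7,5'-tris-O-TBS-3',4'-O-isopropylidene-(−)-epigallocatechin | O[C@@H]1Cc2c(O[Si](C)(C)C(C)(C)C)cc(O[Si](C)(C)C(C)(C)C)cc2O[C@@H]1c1cc(O[Si](C)(C)C(C)(C)C)c2OC(C)(C)Oc2c1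
F4 | step 10 | 4β-(2-ethoxyethoxy)-5,7,5'-tris-O-TBS-3',4'-O-isopropylidene-(−)-epigallocatechin | CCOCCO[C@H]1c2c(O[Si](C)(C)C(C)(C)C)cc(O[Si](C)(C)C(C)(C)C)cc2O[C@H](c2cc(O[Si](C)(C)C(C)(C)C)c3OC(C)(C)Oc3c2)[C@@H]1O
F5 | step 10 | 3-O-[3,4,5-tris(TBS-oxy)benzoate] of F4 | CCOCCO[C@H]1c2c(O[Si](C)(C)C(C)(C)C)cc(O[Si](C)(C)C(C)(C)C)cc2O[C@H](c2cc(O[Si](C)(C)C(C)(C)C)c3OC(C)(C)Oc3c2)[C@@H]1OC(=O)c1cc(O[Si](C)(C)C(C)(C)C)c(O[Si](C)(C)C(C)(C)C)c(O[Si](C)(C)C(C)(C)C)c1
F6 | step 10 | protected epigallocatechin 3-O-gallate-(4β→8)-epigallocatechin dimer (lower 3-OH free) | O=C(O[C@@H]1[C@@H](c2c(O[Si](C)(C)C(C)(C)C)cc(O[Si](C)(C)C(C)(C)C)c3c2O[C@H](c2cc(O[Si](C)(C)C(C)(C)C)c4OC(C)(C)Oc4c2)[C@H](O)C3)c2c(O[Si](C)(C)C(C)(C)C)cc(O[Si](C)(C)C(C)(C)C)cc2O[C@@H]1c1cc(O[Si](C)(C)C(C)(C)C)c2OC(C)(C)Oc2c1)c1cc(O[Si](C)(C)C(C)(C)C)c(O[Si](C)(C)C(C)(C)C)c(O[Si](C)(C)C(C)(C)C)c1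
F7 | step 10 | protected epigallocatechin-(4β→8)-epigallocatechin 3-O-gallate-(4β→8)-epigallocatechin trimer with 5'-OTBS groups (top and bottom 3-OH free) | O=C(O[C@@H]1[C@@H](c2c(O[Si](C)(C)C(C)(C)C)cc(O[Si](C)(C)C(C)(C)C)c3c2O[C@H](c2cc(O[Si](C)(C)C(C)(C)C)c4OC(C)(C)Oc4c2)[C@H](O)C3)c2c(O[Si](C)(C)C(C)(C)C)cc(O[Si](C)(C)C(C)(C)C)c([C@H]3c4c(O[Si](C)(C)C(C)(C)C)cc(O[Si](C)(C)C(C)(C)C)cc4O[C@H](c4cc(O[Si](C)(C)C(C)(C)C)c5OC(C)(C)Oc5c4)[C@@H]3O)c2O[C@@H]1c1cc(O[Si](C)(C)C(C)(C)C)c2OC(C)(C)Oc2c1)c1cc(O[Si](C)(C)C(C)(C)C)c(O[Si](C)(C)C(C)(C)C)c(O[Si](C)(C)C(C)(C)C)c1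
F8 | step 10 | F7 without its three acetonides | O=C(O[C@@H]1[C@@H](c2c(O[Si](C)(C)C(C)(C)C)cc(O[Si](C)(C)C(C)(C)C)c3c2O[C@H](c2cc(O[Si](C)(C)C(C)(C)C)c(O)c(O)c2)[C@H](O)C3)c2c(O[Si](C)(C)C(C)(C)C)cc(O[Si](C)(C)C(C)(C)C)c([C@H]3c4c(O[Si](C)(C)C(C)(C)C)cc(O[Si](C)(C)C(C)(C)C)cc4O[C@H](c4cc(O[Si](C)(C)C(C)(C)C)c(O)c(O)c4)[C@@H]3O)c2O[C@@H]1c1cc(O[Si](C)(C)C(C)(C)C)c(O)c(O)c1)c1cc(O[Si](C)(C)C(C)(C)C)c(O[Si](C)(C)C(C)(C)C)c(O[Si](C)(C)C(C)(C)C)c1
F9 | step 9 | 8-bromo-3,5,7-tris-O-TBS-3',4'-O-isopropylidene-(−)-epicatechin | CC(C)(C)[Si](C)(C)O[C@@H]1Cc2c(O[Si](C)(C)C(C)(C)C)cc(O[Si](C)(C)C(C)(C)C)c(Br)c2O[C@@H]1c1ccc2OC(C)(C)Oc2c1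
F10 | step 9 | 8-bromo-4β-(2-ethoxyethoxy)-3,5,7-tris-O-TBS-3',4'-O-isopropylidene-(−)-epicatechin | CCOCCO[C@H]1c2c(O[Si](C)(C)C(C)(C)C)cc(O[Si](C)(C)C(C)(C)C)c(Br)c2O[C@H](c2ccc3OC(C)(C)Oc3c2)[C@@H]1O[Si](C)(C)C(C)(C)C
F11 | step 9 | protected trimer 12 carrying bromine at C8 of its top unit | O=C(O[C@@H]1[C@@H](c2c(O[Si](C)(C)C(C)(C)C)cc(O[Si](C)(C)C(C)(C)C)c3c2O[C@H](c2ccc4OC(C)(C)Oc4c2)[C@H](O[Si](C)(C)C(C)(C)C)C3)c2c(O[Si](C)(C)C(C)(C)C)cc(O[Si](C)(C)C(C)(C)C)c([C@H]3c4c(O[Si](C)(C)C(C)(C)C)cc(O[Si](C)(C)C(C)(C)C)c(Br)c4O[C@H](c4ccc5OC(C)(C)Oc5c4)[C@@H]3O[Si](C)(C)C(C)(C)C)c2O[C@@H]1c1ccc2OC(C)(C)Oc2c1)c1cc(O[Si](C)(C)C(C)(C)C)c(O[Si](C)(C)C(C)(C)C)c(O[Si](C)(C)C(C)(C)C)c1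
F12 | step 11 | tris(3',4'-O-isopropylidene) derivative of the target with all other hydroxyls free | O=C(O[C@@H]1[C@@H](c2c(O)cc(O)c3c2O[C@H](c2cc(O)c4OC(C)(C)Oc4c2)[C@H](O)C3)c2c(O)cc(O)c([C@H]3c4c(O)cc(O)cc4O[C@H](c4cc(O)c5OC(C)(C)Oc5c4)[C@@H]3O)c2O[C@@H]1c1cc(O)c2OC(C)(C)Oc2c1)c1cc(O)c(O)c(O)c1
F13 | step 11 | dodeca(benzyl carbonate) of F12 (all twelve phenols carbonated) | O=C(O[C@@H]1[C@@H](c2c(OC(=O)OCc9ccccc9)cc(OC(=O)OCc9ccccc9)c3c2O[C@H](c2cc(OC(=O)OCc9ccccc9)c4OC(C)(C)Oc4c2)[C@H](O)C3)c2c(OC(=O)OCc9ccccc9)cc(OC(=O)OCc9ccccc9)c([C@H]3c4c(OC(=O)OCc9ccccc9)cc(OC(=O)OCc9ccccc9)cc4O[C@H](c4cc(OC(=O)OCc9ccccc9)c5OC(C)(C)Oc5c4)[C@@H]3O)c2O[C@@H]1c1cc(OC(=O)OCc9ccccc9)c2OC(C)(C)Oc2c1)c1cc(OC(=O)OCc9ccccc9)c(OC(=O)OCc9ccccc9)c(OC(=O)OCc9ccccc9)c1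
F14 | step 11 | F13 without its three acetonides | O=C(O[C@@H]1[C@@H](c2c(OC(=O)OCc9ccccc9)cc(OC(=O)OCc9ccccc9)c3c2O[C@H](c2cc(OC(=O)OCc9ccccc9)c(O)c(O)c2)[C@H](O)C3)c2c(OC(=O)OCc9ccccc9)cc(OC(=O)OCc9ccccc9)c([C@H]3c4c(OC(=O)OCc9ccccc9)cc(OC(=O)OCc9ccccc9)cc4O[C@H](c4cc(OC(=O)OCc9ccccc9)c(O)c(O)c4)[C@@H]3O)c2O[C@@H]1c1cc(OC(=O)OCc9ccccc9)c(O)c(O)c1)c1cc(OC(=O)OCc9ccccc9)c(OC(=O)OCc9ccccc9)c(OC(=O)OCc9ccccc9)c1
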